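**Retrosynthetic overview**
1. Ester C6–O bond last: target ⇒ 4β,6α-diol + silyl-protected 4-hydroxybenzoic acid (from 4-bromophenol and CO2); the 6α-carbinol comes from hydroxyl-directed reduction of a β-hydroxy enone.
2. C4–i-Pr bond and the C4/C5 stereocentres: β-hydroxy enone ⇒ bicyclic silyl vinylogous ester + isopropyl-cerium reagent.
3. Five-membered ring (formed second): vinylogous ester ⇒ monocyclic keto ester by Dieckmann closure of C4–C5.
4. Quaternary C1: keto ester ⇒ prochiral 3,6-dimethylcyclohepta-2,6-dienone + zinc ester homoenolate (desymmetrising conjugate addition).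
5. Seven-membered ring (formed first): dienone ⇒ 3-methylcyclohex-2-enone by α′-methylation and one-carbon oxidative ring expansion of a siloxycyclopropane.

Convention: locants C1–C10 in the text follow daucane numbering (C1 = methyl-bearing ring-fusion carbon, C4 = carbinol carbon bearing i-Pr, C5 = ring-fusion CH, C6 = ester carbon, C7=C8 with CH3 on C8); β is the face of the C1 methyl.
Assumption: the sense of induction of the chiral NHC–Cu catalyst in step 4 is not predicted here; the ligand enantiomer that gives the (S)-keto ester is used.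

**Step 1**
Reactants: 1 3-methylcyclohex-2-en-1-one
Product: 3 trimethyl[(2,5-dimethylcyclohexa-1,5-dien-1-yl)oxy]silane, via 3,6-dimethylcyclohex-2-en-1-one 2 (not isolated)
Conditions: LDA (1.05 equiv), THF, −78 °C; MeI (1.1 equiv), −78 → 0 °C; then LDA (1.1 equiv), −78 °C; TMSCl (1.3 equiv), −78 → 0 °C
Reagents that add atoms: iodomethane (CI); chlorotrimethylsilane (C[Si](C)(C)Cl)
Why: Kinetic α′-deprotonation gives the cross-conjugated enolate, which is C-methylated (enolate alkylation), and a second kinetic α′-deprotonation with O-silylation gives the 2-silyloxy-1,3-diene, destroying the stereocentre of 2.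

**Step 2**
Reactants: 3 trimethyl[(2,5-dimethylcyclohexa-1,5-dien-1-yl)oxy]silane
Product: 4 trimethyl[(3,6-dimethylbicyclo[4.1.0]hept-2-en-1-yl)oxy]silane
Conditions: Et2Zn (1.5 equiv), CH2I2 (1.5 equiv), Et2O, 0 °C → rt; cold aq. NH4Cl/pyridine work-up
Reagents that add atoms: diiodomethane (ICI)
Why: Furukawa-modified Simmons–Smith cyclopropanation is selective for the electron-rich silyl enol ether double bond of a 2-silyloxydiene over the trisubstituted alkene; the product is racemic and its stereocentres are erased in step 3.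

**Step 3**
Reactants: 4 trimethyl[(3,6-dimethylbicyclo[4.1.0]hept-2-en-1-yl)oxy]silane
Product: 6 3,6-dimethylcyclohepta-2,6-dien-1-one, via β-chloro ketone 5 (not isolated)
Conditions: FeCl3 (2.2 equiv), DMF, 0 °C → rt; then NaOAc, MeOH, reflux
Reagents that add atoms: none
Why: Ito–Saegusa oxidative ring expansion: Fe(III) oxidises the siloxycyclopropane, β-scission of the internal cyclopropane bond gives the tertiary ring-expanded radical that is trapped as the β-chloro ketone, and NaOAc dehydrochlorinates it (E1cB) to the symmetric cross-conjugated cycloheptadienone, which has no stereocentre.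

**Step 4**
Reactants: 6 3,6-dimethylcyclohepta-2,6-dien-1-one; 7 ethyl 3-iodopropanoate
Product: 10 ethyl 3-[(1S)-1,5-dimethyl-3-oxocyclohept-4-en-1-yl]propanoate, via zinc homoenolate 8 (not isolated), via silyl dienol ether 9 (not isolated)
Conditions: 7, Zn dust (TMSCl-activated), THF, 35 °C; then 6, Cu(OTf)2 (5 mol %), chiral sulfonate-NHC–Ag complex (3 mol %), TMSCl (2 equiv), THF–DMA, −30 → 0 °C; 1 M HCl work-up
Reagents that add atoms: none
Why: Proposed new method: Zn-to-Cu transmetalation of the zinc ester homoenolate gives a chiral NHC–Cu(I) alkyl that π-complexes one enone of the Cs-symmetric dienone, adds at the β-methyl carbon via Cu(III) and reductively eliminates with TMSCl trapping to the cross-conjugated silyl dienol ether, which cannot add a second time and is hydrolysed to the enone on work-up; because the two enone units are mirror-related, the catalyst's ordinary enantiofacial preference for β-methyl cycloalkenones alone fixes the quaternary C1 stereocentre as (S); the closest known reactions are NHC–Cu-catalysed asymmetric conjugate additions of dialkylzinc reagents to β-substituted cyclic enones and the achiral Cu/TMSCl-promoted conjugate addition of zinc homoenolates.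

**Step 5**
Reactants: 10 ethyl 3-[(1S)-1,5-dimethyl-3-oxocyclohept-4-en-1-yl]propanoate
Product: 12 (8aS)-4-[(tert-butyldimethylsilyl)oxy]-6,8a-dimethyl-1,2,8,8a-tetrahydroazulen-3(7H)-one, via potassium diketonate 11 (not isolated)
Conditions: KOt-Bu (1.1 equiv), THF, 0 °C → rt; then TBSCl (1.2 equiv), 0 °C → rt
Reagents that add atoms: tert-butyldimethylsilyl chloride (CC(C)(C)[Si](C)(C)Cl)
Why: Dieckmann condensation of the α′-enolate onto the ester (5-exo-trig) is driven by β-diketonate formation, and O-silylation gives the thermodynamically preferred silyl enol ether (double bond exocyclic to the cyclopentanone and linearly conjugated with C7=C8, the O-silyl isomers interconverting by 1,5-silyl shift); C1 is untouched.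

**Step 6**
Reactants: 12 (8aS)-4-[(tert-butyldimethylsilyl)oxy]-6,8a-dimethyl-1,2,8,8a-tetrahydroazulen-3(7H)-one
Product: 15 (3R,3aR,8aS)-3-hydroxy-6,8a-dimethyl-3-(propan-2-yl)-2,3,3a,7,8,8a-hexahydroazulen-4(1H)-one, via silyl dienol ether carbinol 13 (not isolated), via 3a-epimeric hydroxy ketone 14 (not isolated)
Conditions: i-PrMgCl (2 equiv), CeCl3 (2.2 equiv), THF, −78 °C; AcOH quench at −78 °C; then TBAF (1.2 equiv), AcOH (1.2 equiv), THF, 0 °C; then DBU (10 mol %), CH2Cl2, rt
Reagents that add atoms: isopropylmagnesium chloride (CC(C)[Mg]Cl)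
Why: Organocerium 1,2-addition to the vinylogous ester carbonyl (Stork–Danheiser-type addition, kept non-acidic so the tertiary alcohol survives) occurs anti to the pseudoaxial C1 methyl and sets C4 (i-Pr α, OH β), buffered fluoride unmasks the enone, and DBU equilibrates the α-carbon C5 to the trans-fused epimer in which i-Pr is anti to C6 and the 4-OH hydrogen-bonds the C6 carbonyl.

**Step 7**
Reactants: 15 (3R,3aR,8aS)-3-hydroxy-6,8a-dimethyl-3-(propan-2-yl)-2,3,3a,7,8,8a-hexahydroazulen-4(1H)-one
Product: 16 (3R,3aS,4S,8aS)-6,8a-dimethyl-3-(propan-2-yl)-1,2,3,3a,4,7,8,8a-octahydroazulene-3,4-diol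
Conditions: Me4NBH(OAc)3 (5 equiv), MeCN–AcOH (1:1), −30 → 0 °C
Reagents that add atoms: none
Why: Evans–Saksena hydroxyl-directed reduction: the acetoxyborohydride exchanges onto the 4β-OH and delivers hydride intramolecularly to the β face of the C6 carbonyl, giving the 1,3-anti 6α-alcohol with 1,2-selectivity and without base that could epimerise C5.

**Step 8**
Reactants: 17 4-bromophenol
Product: 20 4-[(tert-butyldimethylsilyl)oxy]benzoic acid, via aryl silyl ether 18 (not isolated), via aryllithium 19 (not isolated)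
Conditions: NaH (1.05 equiv), THF, 0 °C; TBSCl (1.0 equiv), rt; then n-BuLi (1.05 equiv), −78 °C; CO2, −78 → 0 °C; 1 M HCl to pH 4
Reagents that add atoms: tert-butyldimethylsilyl chloride (CC(C)(C)[Si](C)(C)Cl); carbon dioxide (O=C=O)
Why: In situ O-silylation, bromine–lithium exchange and carboxylation of the aryllithium with CO2 give the protected acid in one flask; no stereocentre is involved.

**Step 9**
Reactants: 16 (3R,3aS,4S,8aS)-6,8a-dimethyl-3-(propan-2-yl)-1,2,3,3a,4,7,8,8a-octahydroazulene-3,4-diol; 20 4-[(tert-butyldimethylsilyl)oxy]benzoic acid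
Product: 22 (3R,3aS,4S,8aS)-3-hydroxy-6,8a-dimethyl-3-(propan-2-yl)-1,2,3,3a,4,7,8,8a-octahydroazulen-4-yl 4-hydroxybenzoate, via silyl-protected ester 21 (not isolated)
Conditions: 20 (1.5 equiv), DCC (1.5 equiv), DMAP (0.3 equiv), CH2Cl2, rt; then TBAF (1.5 equiv), AcOH (1.5 equiv), THF, 0 °C
Reagents that add atoms: none
Why: Steglich esterification acylates only the secondary allylic 6α-OH (the tertiary 4-OH is inert) with retention at C6, and buffered fluoride then removes the phenolic silyl group without cleaving the aryl ester.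

**Compound list**
1 | 3-methylcyclohex-2-en-1-one | CC1=CC(=O)CCC1 | starting material
2 | 3,6-dimethylcyclohex-2-en-1-one (racemic) | CC1=CC(=O)C(C)CC1 | intermediate
3 | trimethyl[(2,5-dimethylcyclohexa-1,5-dien-1-yl)oxy]silane | CC1=C(O[Si](C)(C)C)C=C(C)CC1 | intermediate
4 | trimethyl[(3,6-dimethylbicyclo[4.1.0]hept-2-en-1-yl)oxy]silane (racemic, cis-fused cyclopropane) | CC1=CC2(O[Si](C)(C)C)CC2(C)CC1 | intermediate
5 | 6-chloro-3,6-dimethylcyclohept-2-en-1-one (racemic) | CC1=CC(=O)CC(C)(Cl)CC1 | intermediate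
6 | 3,6-dimethylcyclohepta-2,6-dien-1-one | CC1=CC(=O)C=C(C)CC1 | intermediate
7 | ethyl 3-iodopropanoate | CCOC(=O)CCI | starting material
8 | (3-ethoxy-3-oxopropyl)zinc iodide | CCOC(=O)CC[Zn]I | intermediate
9 | ethyl 3-[(1S)-1,5-dimethyl-3-[(trimethylsilyl)oxy]cyclohepta-2,4-dien-1-yl]propanoate | CC1=CC(O[Si](C)(C)C)=C[C@@](C)(CC1)CCC(=O)OCC | intermediate
10 | ethyl 3-[(1S)-1,5-dimethyl-3-oxocyclohept-4-en-1-yl]propanoate | CC1=CC(=O)C[C@@](C)(CC1)CCC(=O)OCC | intermediate
11 | potassium (8aS)-6,8a-dimethyl-3-oxo-1,2,3,7,8,8a-hexahydroazulen-4-olate | CC1=CC([O-])=C2[C@@](C)(CC1)CCC2=O.[K+] | intermediate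
12 | (8aS)-4-[(tert-butyldimethylsilyl)oxy]-6,8a-dimethyl-1,2,8,8a-tetrahydroazulen-3(7H)-one | CC1=CC(O[Si](C)(C)C(C)(C)C)=C2[C@@](C)(CC1)CCC2=O | intermediate
13 | (3R,8aS)-4-[(tert-butyldimethylsilyl)oxy]-6,8a-dimethyl-3-(propan-2-yl)-1,2,3,7,8,8a-hexahydroazulen-3-ol | CC1=CC(O[Si](C)(C)C(C)(C)C)=C2[C@@](C)(CC1)CC[C@@]2(O)C(C)C | intermediate
14 | (3R,3aS,8aS)-3-hydroxy-6,8a-dimethyl-3-(propan-2-yl)-2,3,3a,7,8,8a-hexahydroazulen-4(1H)-one (cis-fused 3a-epimer; 4β-hydroxy-5βH-dauc-7-en-6-one) | CC1=CC(=O)[C@H]2[C@@](C)(CC1)CC[C@@]2(O)C(C)C | intermediate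
15 | (3R,3aR,8aS)-3-hydroxy-6,8a-dimethyl-3-(propan-2-yl)-2,3,3a,7,8,8a-hexahydroazulen-4(1H)-one (trans-fused; 4β-hydroxy-5αH-dauc-7-en-6-one) | CC1=CC(=O)[C@@H]2[C@@](C)(CC1)CC[C@@]2(O)C(C)C | intermediate
16 | (3R,3aS,4S,8aS)-6,8a-dimethyl-3-(propan-2-yl)-1,2,3,3a,4,7,8,8a-octahydroazulene-3,4-diol (5αH-dauc-7-ene-4β,6α-diol) | CC1=C[C@H](O)[C@@H]2[C@@](C)(CC1)CC[C@@]2(O)C(C)C | intermediate
17 | 4-bromophenol | Oc1ccc(Br)cc1 | starting material
18 | (4-bromophenoxy)(tert-butyl)dimethylsilane | CC(C)(C)[Si](C)(C)Oc1ccc(Br)cc1 | intermediate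
19 | [4-[(tert-butyldimethylsilyl)oxy]phenyl]lithium | [Li]c1ccc(O[Si](C)(C)C(C)(C)C)cc1 | intermediate
20 | 4-[(tert-butyldimethylsilyl)oxy]benzoic acid | CC(C)(C)[Si](C)(C)Oc1ccc(cc1)C(=O)O | intermediate
21 | (3R,3aS,4S,8aS)-3-hydroxy-6,8a-dimethyl-3-(propan-2-yl)-1,2,3,3a,4,7,8,8a-octahydroazulen-4-yl 4-[(tert-butyldimethylsilyl)oxy]benzoate | CC1=C[C@H](OC(=O)c2ccc(O[Si](C)(C)C(C)(C)C)cc2)[C@@H]2[C@@](C)(CC1)CC[C@@]2(O)C(C)C | intermediate
22 | (3R,3aS,4S,8aS)-3-hydroxy-6,8a-dimethyl-3-(propan-2-yl)-1,2,3,3a,4,7,8,8a-octahydroazulen-4-yl 4-hydroxybenzoate (4β-hydroxy-5αH-dauc-7-en-6α-yl 4-hydroxybenzoate) | CC1=C[C@H](OC(=O)c2ccc(O)cc2)[C@@H]2[C@@](C)(CC1)CC[C@@]2(O)C(C)C | target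

**Totals**
Total step count: 9. Longest linear sequence: 8 (steps 1–7 and 9; step 8 is the side branch).

**Steps most likely to fail and their fallbacks**

Step 4 (proposed new desymmetrising conjugate addition; risks are low reactivity of the homoenolate at a β,β-disubstituted carbon and insufficient ee). The fallback uses known chemistry, sets out from 6 and comes back at 10. The same zinc reagent 8 is added to 6 under the established achiral conditions for zinc homoenolates (CuBr·SMe2 cat., TMSCl, HMPA, THF), giving the racemic silyl dienol ether F1. Acidic work-up hydrolyses it to the racemic keto ester F2. Preparative chiral-phase SFC of F2 then gives the (S)-enantiomer, which is 10.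

Step 6 (risks are the facial selectivity of the i-Pr addition at C4, loss of the tertiary alcohol by elimination, and the C5 equilibration). The fallback sets out from 12 and comes back at 15, setting C4 by hydroxyl-directed epoxidation instead of by nucleophile approach.
- After the same organocerium addition to 12 (giving 13), the crude adduct is stirred with 1 M HCl, which effects the Stork–Danheiser transposition to the cross-conjugated dienone F3.
- (S)-Me-CBS/BH3·SMe2 reduces F3 under reagent control to the 6β-dienol F4.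
- VO(acac)2/t-BuOOH epoxidises C4=C5 syn to the hydroxyl, giving the epoxy alcohol F5.
- Dess–Martin periodinane gives the epoxy ketone F6.
- SmI2/MeOH (THF, −90 °C) cleaves the Cα–O bond to the 4β-hydroxy ketone (14/15 mixture), and the same DBU equilibration delivers 15.

Step 7 (risk is that internal hydride delivery is slow or unselective on the enone). The fallback sets out from 15 and comes back at 21, using external hydride followed by inversion. NaBH4/CeCl3 (MeOH, −78 °C), attacking the less hindered α face, gives the 6β-epimeric diol F7. Mitsunobu esterification of F7 with acid 20 (PPh3, DIAD, toluene, 0 °C) inverts C6 and gives 21 directly, which is desilylated as in step 9.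

**Further compounds**
F1 | step 4 | racemic ethyl 3-[1,5-dimethyl-3-[(trimethylsilyl)oxy]cyclohepta-2,4-dien-1-yl]propanoate | CC1=CC(O[Si](C)(C)C)=CC(C)(CC1)CCC(=O)OCC
F2 | step 4 | racemic ethyl 3-(1,5-dimethyl-3-oxocyclohept-4-en-1-yl)propanoate | CC1=CC(=O)CC(C)(CC1)CCC(=O)OCC
F3 | step 6 | (8aS)-6,8a-dimethyl-3-(propan-2-yl)-1,7,8,8a-tetrahydroazulen-4(2H)-one (dauca-4,7-dien-6-one) | CC1=CC(=O)C2=C(C(C)C)CC[C@]2(C)CC1
F4 | step 6 | (4R,8aS)-6,8a-dimethyl-3-(propan-2-yl)-1,2,4,7,8,8a-hexahydroazulen-4-ol (dauca-4,7-dien-6β-ol) | CC1=C[C@@H](O)C2=C(C(C)C)CC[C@]2(C)CC1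
F5 | step 6 | 4β,5β-epoxydauc-7-en-6β-ol | CC1=C[C@@H](O)[C@]23O[C@@]2(C(C)C)CC[C@]3(C)CC1
F6 | step 6 | 4β,5β-epoxydauc-7-en-6-one | CC1=CC(=O)[C@]23O[C@@]2(C(C)C)CC[C@]3(C)CC1
F7 | step 7 | (3R,3aS,4R,8aS)-6,8a-dimethyl-3-(propan-2-yl)-1,2,3,3a,4,7,8,8a-octahydroazulene-3,4-diol (5αH-dauc-7-ene-4β,6β-diol) | CC1=C[C@@H](O)[C@@H]2[C@@](C)(CC1)CC[C@@]2(O)C(C)C
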